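A closed, stirred vessel at constant volume holds starting material with some protic impurity, and the flasks differ in their temperature history.

the same everywhere: starting material 0.22 M; protic impurity 0.0440 M; time 2.0 min

| charge | temperature | remark |
|---|---|---|
| summer | 100 °C |  |
| dawn | 70 °C |  |
| dusk | 130 °C |  |
| winter |  | at 70 °C until 40 s, from then on at 130 °C |

    starting material → target (k1 = 0.038 /s, Ea1 = 92.0 kJ/mol)
    starting material → side product A (k2 = 0.0014 /s, Ea2 = 113 kJ/mol)
    starting material + target → side product B (k3 = 0.21 /M/s, Ea3 = 74.0 kJ/mol)
    starting material → decomposition product (k4 = 2.7 × 10⁻⁴ /s, Ea4 = 107 kJ/mol)
    starting material + protic impurity → quenched substrate (k5 = 51 /M/s, Ea5 = 52.0 kJ/mol)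
    (constants at 70 °C)

- in percentages every species weighs as the starting material in it: one side product B counts as two
- all constants are for 70 °C and move with temperature by the activation energies

- the flask that comes out highest in amount of target, in percent of the starting material charged, or "all alike" when all lie within 1.5 percentage points (summer / dawn / dusk / winter / all alike)
- target at the end, in percent of the starting material charged, summer
- target at the end, in percent of the starting material charged, dawn
- target at the end, in percent of the starting material charged, dusk
- target at the end, in percent of the starting material charged, winter

1. The protic impurity goes first. In dawn it removes starting material with a rate constant of 2.24 /s, faster than steps 1, 2 and 4 together. In dusk it is also faster. So 0.176 M of starting material remains for the other steps.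

2. Steps 1 and 3 both scale with starting material, so their ratio depends on target alone. The balance amount is the constant of step 1 over that of step 3, 0.181 M at 70 °C: the target level at which step 1 makes target as fast as step 3 removes it. The leak amount is steps 2 and 4 over step 3, 0.007952 M. Each starting material consumed then leaves (balance − target)/(balance + leak + target) of target, the instantaneous selectivity.

3. Two extremes for dawn come from freezing target in that fraction. Frozen at nil, it gives 76.6% of the charge. Frozen at its end value from the start, it gives 33.1%. Target climbs from nil to its end value, so dawn lies between them.

4. Frozen midway, the same fraction gives a quadratic, and dawn ends near 0.0978 M, or 44.4%. The selectivity is lower at that end value than at nil, so target gains more per starting material consumed early than late, and this figure should read slightly high. Starting material in dawn then decays at about 0.0499 /s, a lifetime of 20.0 s, shorter than 120 s, so it should fall to about 0.200% of the charge by the end of dawn.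

5. Step 1 has a higher activation energy than step 3, so the balance amount rises with heat. In dusk it is 0.463 M with leak 0.0582 M, which gives 0.122 M, or 55.3%. In summer the balance is 0.301 M with leak 0.0233 M, which gives 0.113 M, or 51.3%.

6. Winter spends its first 40 s under the dawn balance, and about 0.0239 M of starting material survives that stage. The cold stage of winter is reckoned to make 0.0890 M of target. The remainder then converts under the dusk balance, for a total of 0.104 M, or 47.1%. The reckoning therefore chooses dusk.

7. The forecast names dusk, with 50.3% for summer, 42.6% for dawn, 54.7% for dusk and 45.3% for winter, and it reckons that “Summer and dusk finish”.

8. The simulation gives dusk as highest, with 50.3% in summer, 42.6% in dawn, 54.7% in dusk and 45.3% in winter.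

The neighbour of dawn charged with 0.075 M of protic impurity keeps the dawn balance amount 0.181 M and the dawn leak, but leaves 0.145 M of starting material after the quench. Frozen midway, the fraction gives 0.0862 M of target in that neighbour, or 39.2% of the charge. Simulated, the neighbour ends at 2.00 min with 37.9% target and 34.1% quenched substrate.

All constants were set for the occasion; the rest is arithmetic.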